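- At the full charge the dimer step removes substrate at 6.80 × 10⁻⁵ s⁻¹, which is close to the 7.1 × 10⁻⁵ s⁻¹ of the step to intermediate A, so neither can be dropped.

substrate 0.10 M; time 6.0 h

    substrate → target (k1 = 1.7 × 10⁻⁶ s⁻¹)
    2 substrate → homo dimer (k2 = 3.4 × 10⁻⁴ M⁻¹ s⁻¹)
    substrate → intermediate A (k3 = 7.1 × 10⁻⁵ s⁻¹)
    intermediate B → side product (k4 = 0.0015 s⁻¹)
    intermediate A → target (k5 = 4.0 × 10⁻⁶ s⁻¹)
    substrate ⇌ intermediate B (K6 = 0.39, k6 = 3.8 × 10⁻⁵ s⁻¹)
    intermediate B ⇌ intermediate C (K7 = 9.1, k7 = 3.5 × 10⁻⁵ s⁻¹)

* why nothing more happens at 6.0 h, or that something still does (forward and back rates have come level / all of the substrate has reacted / it is still moving)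
* how much of the substrate has reacted by 6.0 h
* how much target there is at 6.0 h, in percent of the substrate charged
* how much intermediate A there is at 6.0 h, in percent of the substrate charged

- percent here means substrate units held: one homo dimer counts as two
- two of one species on the left: rate k times its square, two consumed each time
- the reaction counts as stopped when no species that holds the substrate changes by six tenths of a point or more over the second half of the time
- run time (flask): 6.0 h

- We follow the fraction of substrate left, not the products: each product of a first-order step from substrate grows as its constant times the area under that fraction.
- Intermediate B has a half-life of 7.70 min on the way to side product, short against 6.0 h, so we use the steady-state approximation: of what enters, 93.9% goes on to side product.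
- The loss constant, the sum of the first-order drains on substrate, is then 1.08 × 10⁻⁴ s⁻¹.
- The constant of the step to intermediate A must be known best, since it makes 65.5% of the loss constant and sets the amount of intermediate A directly.
- For conversion the forward constant into intermediate B comes next, at 32.9% of the loss constant, and the dimer constant after it: the dimer drain shrinks with c substrate, and at half the charge it is 3.40 × 10⁻⁵ s⁻¹, less than the 3.57 × 10⁻⁵ s⁻¹ of that route.
- The return from intermediate B costs 2.14% of it, and the direct step to target makes 1.57%, so these two can be rough for conversion.
- Exchange with intermediate C runs at 2.33% of the drain to side product, so we leave it out.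
- Put g = 0.627 and let the divisor be one plus g times (one minus exp(−loss constant × time)), here 1.57. The fraction left is the exponential over the divisor: 6.14% at 6.0 h, but 21.7% at half that time, so the flask is still moving.
- The exposure, the area under the fraction left, equals ln(divisor) over the dimer rate at the charge1.83 h.
- So 46.9% of intermediate A is made. At most 8.64% of it moves on, which leaves between 42.8% and that figure standing. Target is 1.12% direct plus at most 4.05%; our reckoning stops at these ranges.
- The forecast says it is still moving, with 93.9% conversion, 4% target and 44% intermediate A, and its ground is "Intermediate B is drained fast, so treat it as steady state".
- The simulation gives it is still moving, with 93.8% conversion, 3.90% target and 44.1% intermediate A.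
- Per unit of its own concentration, substrate enters intermediate A 17.8 times as fast as intermediate A leaves for target. This flask holds 44.1% of intermediate A against 3.90% of target, and intermediate A standing plus its 2.78% net turnover into target comes to 46.9%, beside the 46.9% from the exposure. The neighbour flask stopped at 1.5 h has an exposure of 1.00 h, which makes 25.6%, and it holds 25.3% of intermediate A.

Its constants are those of an exercise; the run is a simulation.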